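## Structural features

The target is a trans-fused bicyclo[5.3.0]decane (hydroazulene, azulene numbering used throughout). Ring A is a cyclopentane with a trisubstituted epoxide at C1–C2 (methyl on C2). Ring B is a cycloheptane with isopropyl at C4, the 3-hydroxy-4-methoxybenzoate ester at C5 and a tertiary methyl carbinol at C7, so the two oxygenated ring-B carbons are separated by the C6 methylene. There are seven stereocentres: C1, C2, C3a, C4, C5, C7 and C8a. C8a–C3a–C4–C5 is a contiguous run of four, the ring fusion is trans, and the ester oxygen, the isopropyl group, the C7 hydroxyl and the epoxide oxygen all lie on the α face. The fragile groups are the epoxide (acid), the tertiary alcohol (elimination), the aryl ester (base, hard nucleophiles) and the free phenol. The real difficulty is the seven-membered ring with its 1,3-dioxygenation, the need to tell the two oxygenated carbons apart, and the four contiguous stereocentres around the ring fusion. The key step exploits the pattern C5(O)–C6H2–C7(O) with C4 (isopropyl) next to C5 and trans carbon substituents on C3a and C8a. C5 and C4–C3a come from the carbonyl and alkene of a dienone enolate, C7 and C8–C8a from the carbonyl and alkene of an acryloylsilane, and C6 is the enolate methylene.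

## Logic of the disconnections

31 ⇒ 30: the phenol O–CH2 bond is cut. The phenol must be masked while the ester is carried through a Mitsunobu step and a peracid. The forward step must remove the group without opening the epoxide or cleaving the ester.

30 ⇒ 29: the two C–O bonds of the epoxide at C1 and C2 are cut. This removes two stereocentres and leaves a single alkene. The forward step needs α-face attack on the ring-A alkene.

29 ⇒ 26: the C3–H bond is cut and the C1=C2 alkene is moved back to C2=C3 with a hydroxyl on C1. The C1 carbinol is what ring-closing metathesis delivers and what the annulation uses as its control element, so it can be spent here. The forward step needs substitution with inversion at hindered C1, not at C3.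

26 ⇒ 25 ⇒ 24: the O–Si bond on C1 and then the C2=C3 bond of ring A are cut, which opens ring A to a vinyl group on C3a and an isopropenyl carbinol on C8a. The gain is a monocyclic cycloheptane. The forward metathesis must close a trans-fused cyclopentene with a trisubstituted alkene.

24 ⇒ 21 + 22: the ester C(=O)–O bond at C5 is cut. Acylation is placed this early so that the ester itself protects O-5 during the later Mitsunobu step. The forward step must acylate the secondary hydroxyl and leave the tertiary one.

21 ⇒ 20: the C7–CH3 bond is cut. This removes the C7 stereocentre and reveals a β-hydroxy ketone. The forward addition must come from the face opposite O-5 and must not enolise or fragment the aldol.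

20 ⇒ 18: the C5–H bond and the enol O–Si bond are cut, which gives a cycloheptenone whose two oxygenated carbons are already distinct (ketone at C5, silyl enol ether at C7). The forward hydride must enter anti to the isopropyl group. C4 in 18 cannot be corrected with base, because enolisation towards C6 is faster and would move the enol ether into conjugation, so C4 has to come out right in the quench of the annulation.

18 ⇒ 8 + 14: the C6–C7 and C3a–C8a bonds are cut. The first is made when the enolate carbon adds to the acylsilane carbonyl, the second in the sigmatropic step, not both in the Cope rearrangement. The gain is ring B and three stereocentres in one operation. The step demands a Z alkene in 8, an E alkene in 14, and facial control by the carbinol stereocentre of 8.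

8 ⇒ 7 ⇒ 6 ⇒ 5 ⇒ 3 ⇒ 1 + 2: in turn, the acylsilane is taken back to its carbinol, the Z alkene to an alkyne, the secondary silyl ether to the alcohol, the C–Si bond to an O–Si bond (retro-Brook), and the alkynyl–carbinol C–C bond is cut. Silicon can only be brought in as an electrophile, so it arrives on oxygen and is moved to carbon. The alkynylation must set the one stereocentre that later steers the annulation.

14 ⇒ 12 + 13, then 12 ⇒ 11 ⇒ 9 + 10: the trisubstituted C=C bond, then the acyl C–C bond, then the P–C bond are cut. Acylating a phosphonate that already carries the branched chain avoids C-alkylating a ketophosphonate with a secondary halide. The olefination must give the E isomer.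

## Other disconnections considered

Alternative 1: The cut is the ring-A bond C3–C3a at a cyclopentenone stage. In the forward step Ph3PAuCl with AgSbF6 would trigger 1,2-shift of a propargylic pivalate and closure of the alkyne terminus onto the alkene carbon that becomes C3a, giving cyclopentenone A1.
- In its favour: the cyclisation is catalytic and mild, and transfer of chirality from the propargylic carbinol to the ring carbon is an established feature of it. A1 already holds C3a and C4. Its enone invites trans conjugate addition to set C8a, and trapping the resulting enolate would place the ring-A alkene at C1=C2 without any transposition.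
- Against it: A1 contains two of the seven stereocentres and none of ring B. The cycloheptane, C5 and C7 would all have to be built afterwards, including a medium-ring closure with no built-in control at C5. C4 would have to be set in an acyclic precursor next to the carbinol.
- Comparison: the key step of Alternative 1 makes one C–C bond and the easy ring; the chosen one makes two C–C bonds, the hard ring and three stereocentres. Alternative 1 is better on absolute stereocontrol (chirality transfer against an untested induction) and on C4 (not set by an enolate protonation), and equal or better on the position of the ring-A alkene. It is worse on step economy after the key step and leaves the seven-membered ring closure unsolved.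

Alternative 2: The cut is the C4–C5 bond. In the forward step Me2AlCl would promote an intramolecular carbonyl-ene reaction between a C5 aldehyde and a 2-methylprop-1-enyl group on C3a, with transfer of a methyl hydrogen, closing ring B to give A2.
- In its favour: two adjacent stereocentres and ring B are formed together, and C7 is already a protected tertiary carbinol, so no methyl addition to a ring ketone is needed. The enol triflate of A2 puts the C2 methyl and the C1=C2 alkene in place by cross-coupling, which is better than the chosen plan on that point.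
- Against it: ene closure to a seven-membered ring is much less favourable than the six-membered (isopulegol) case, and Prins-type pathways compete. The tertiary silyl ether and the enol triflate must survive the Lewis acid. A2 has the C5 carbinol trans to isopropenyl, whereas the target has the ester oxygen cis to isopropyl, so an inversion at a hindered carbinol is needed. The isopropenyl group must then be hydrogenated in the presence of the ring-A alkene. The precursor needs C3a, C8a and the remote quaternary C7 set without ring bias.
- Comparison: Alternative 2 forms one C–C bond and two stereocentres against two bonds and three stereocentres. Its transition state for a seven-membered ring is not predictable, whereas the boat Cope is stereospecific for the ring fusion. Installing the ester by Mitsunobu inversion would be equal in step count to the reduction and acylation used here. Overall length is not expected to be shorter because the precursor is long.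

Alternative 3: The cut is both ring-B bonds to C7 (C6–C7 and C7–C8). In the forward step a lithiated 2-silyl-1,3-dithiane would open a terminal epoxide at C6, silicon would migrate to the new C5 alkoxide, and the regenerated carbanion would displace a primary chloride at C8, giving A3.
- In its favour: two C–C bonds and ring B are formed in one flask, and O-5 is protected by the migrating silyl group. The C5 configuration comes from the epoxide and C4 from the precursor, so neither depends on a reduction or a protonation, and the ring-A alkene is already at C1=C2. On these three points Alternative 3 is better. The dithiane is a masked C7 ketone, so the later methyl addition faces the same facial question as here (equal).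
- Against it: the ring closure is a seven-membered intramolecular alkylation of a hindered dithiane anion and has to beat intermolecular alkylation. The key step creates no stereocentre, so C8a, C3a, C4 and C5 must all be set beforehand in a long linear precursor. Unmasking the dithiane next to an alkene adds a step.
- Comparison: both plans rest on a Brook rearrangement and make two bonds to close ring B, but the chosen step also creates three stereocentres and is convergent from two small fragments. Alternative 3 is safer at C4 and C5 and longer overall.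

Key step: step 9

Remark on numbering: ring positions in the Why lines follow the azulene numbering of the target (C1/C2 epoxide carbons, C3a/C8a ring fusion, C4 isopropyl carbon, C5 ester carbinol, C7 tertiary carbinol) unless a compound name is quoted; TBS = tert-butyldimethylsilyl.
Remark on step 1: the (S,S) antipode of the ligand is assumed to give the (R)-carbinol; this is an assumption by analogy and must be checked on the first batch.
Remark on starting material: 3-(benzyloxy)-4-methoxybenzoic acid (22), the O-benzyl ether of isovanillic acid, is taken as a purchased compound.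

Step 1
Reactants: 1 methacrolein; 2 tert-butyldimethyl(prop-2-yn-1-yloxy)silane
Product: 3 (3R)-6-(TBS-oxy)-2-methylhex-1-en-4-yn-3-ol
Conditions: (S,S)-ProPhenol (10 mol %), Ph3PO (20 mol %), Me2Zn (3 equiv), 2 (3 equiv), toluene, 0 °C
Reagents that add atoms: none
Why: Catalytic asymmetric alkynylation of an enal with a zinc alkynylide under dinuclear zinc–ProPhenol catalysis; the ligand antipode decides which aldehyde face is attacked, and the assignment should be confirmed by Mosher ester analysis since both antipodes are available.

Step 2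
Reactants: 3 (3R)-6-(TBS-oxy)-2-methylhex-1-en-4-yn-3-ol
Product: 5 (4R)-1-TBS-5-methylhex-5-en-2-yne-1,4-diol (both C1 epimers), via dilithiated alkoxide 4 (not isolated)
Conditions: n-BuLi (1.05 equiv), THF, −78 °C; t-BuLi (1.2 equiv), −78 to −45 °C; AcOH, −78 °C
Reagents that add atoms: none
Why: Retro-[1,2]-Brook rearrangement: the alkoxide formed first makes H-3 non-acidic, so the second base removes a propargylic hydrogen next to the silyloxy group and silicon moves from oxygen to carbon. The new carbinol centre forms as a mixture, which does not matter because it is oxidised in step 5.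

Step 3
Reactants: 5 (4R)-1-TBS-5-methylhex-5-en-2-yne-1,4-diol
Product: 6 (4R)-1-TBS-4-(TBS-oxy)-5-methylhex-5-en-2-yn-1-ol
Conditions: TBSCl (1.1 equiv), imidazole, DMF, 0 °C
Reagents that add atoms: tert-butyldimethylsilyl chloride, CC(C)(C)[Si](C)(C)Cl
Why: Silylation of the less hindered C4 hydroxyl; the C1 hydroxyl is flanked by the bulky silyl group on the same carbon and should react much more slowly.

Step 4
Reactants: 6 (4R)-1-TBS-4-(TBS-oxy)-5-methylhex-5-en-2-yn-1-ol
Product: 7 (2Z,4S)-1-TBS-4-(TBS-oxy)-5-methylhexa-2,5-dien-1-ol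
Conditions: H2 (1 atm), Pd/CaCO3 poisoned with Pb(OAc)2, quinoline, EtOAc, 0 °C
Reagents that add atoms: none
Why: Lindlar semi-hydrogenation: syn addition of hydrogen to the alkyne gives the Z alkene, and the 1,1-disubstituted alkene is left alone under quinoline-poisoned conditions.

Step 5
Reactants: 7 (2Z,4S)-1-TBS-4-(TBS-oxy)-5-methylhexa-2,5-dien-1-ol
Product: 8 (2Z,4S)-1-TBS-4-(TBS-oxy)-5-methylhexa-2,5-dien-1-one
Conditions: Dess–Martin periodinane, NaHCO3, CH2Cl2, 0 °C, dark
Reagents that add atoms: none
Why: Dess–Martin oxidation of an α-silyl allylic alcohol to the acylsilane under buffered, non-basic conditions, which should avoid Brook rearrangement and Z-to-E isomerisation; acylsilanes are photolabile, hence the dark.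

Step 6
Reactants: 9 triethyl phosphite; 10 1-bromo-2-methylpropane
Product: 11 diethyl (2-methylpropyl)phosphonate
Conditions: neat, 150 °C, EtBr distilled off
Reagents that add atoms: none
Why: Michaelis–Arbuzov reaction; removing bromoethane as it forms keeps it from competing as the alkylating agent.

Step 7
Reactants: 11 diethyl (2-methylpropyl)phosphonate
Product: 12 diethyl (4-methyl-2-oxopentan-3-yl)phosphonate
Conditions: 11 (2.1 equiv), n-BuLi (2.0 equiv), THF, −78 °C; EtOAc (1.0 equiv), −78 to 0 °C; aq. NH4Cl
Reagents that add atoms: ethyl acetate, CCOC(C)=O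
Why: C-Acylation of the α-lithiated phosphonate (Claisen-type condensation); the second equivalent of anion deprotonates the ketophosphonate as it forms, and the excess phosphonate is recovered.

Step 8
Reactants: 12 diethyl (4-methyl-2-oxopentan-3-yl)phosphonate; 13 acrolein
Product: 14 (3E)-3-(propan-2-yl)hexa-3,5-dien-2-one
Conditions: Ba(OH)2, THF/H2O (40:1), 0 °C to rt
Reagents that add atoms: none
Why: Horner–Wadsworth–Emmons olefination under mild Ba(OH)2 conditions suited to a base-sensitive enal; α-substituted β-ketophosphonates favour the E-trisubstituted enone (acetyl trans to vinyl). The dienone is used promptly because it can dimerise.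

Step 9
Reactants: 14 (3E)-3-(propan-2-yl)hexa-3,5-dien-2-one; 8 (2Z,4S)-1-TBS-4-(TBS-oxy)-5-methylhexa-2,5-dien-1-one
Product: 18 (2S,3R,4R)-6-(TBS-oxy)-4-[(1S)-1-(TBS-oxy)-2-methylprop-2-en-1-yl]-3-ethenyl-2-(propan-2-yl)cyclohept-5-en-1-one, via lithium dienolate 15 (not isolated), via cyclopropanolate 16 (not isolated), via lithium cycloheptadienolate 17 (not isolated)
Conditions: LiN(i-Pr)2 (1.05 equiv), THF, −80 °C, 14; then 8 in THF, −80 to −30 °C; AcOH/THF, −80 °C; dark
Reagents that add atoms: none
Why: Kinetic enolate 15 adds through its CH2 carbon to the acylsilane carbonyl of 8 (this makes the C6–C7 bond); 1,2-Brook shift of silicon to oxygen gives a siloxyallyl anion that closes onto the ketone carbonyl (3-exo-trig) to the cis-dialkenylcyclopropanolate 16; the oxyanion-accelerated Cope rearrangement of 16 through a boat transition state then cleaves the cyclopropane bond and makes the C3a–C8a bond, closing the seven-membered ring as a [3,3] ring enlargement. The closest known reaction is the Brook rearrangement-mediated (3+4) annulation of β-substituted acryloylsilanes with lithium enolates of alkenyl methyl ketones. In the boat the Z alkene of 8 holds the carbinol carbon inside and the E alkene of 14 holds the vinyl group outside, so C3a and C8a should emerge trans; this needs 8 to stay Z, hence the low temperature and exclusion of light. The absolute sense rests on the silyloxy stereocentre: A(1,3) strain in the Z alkene keeps its C–H in the alkene plane, the new bond should form anti to the larger isopropenyl group (syn to the silyloxy group), and for (S)-8 this gives the (3R,4R) ring configuration. C4 is set when enolate 17 is protonated: A(1,2) strain with isopropyl should push the vinyl group pseudo-axial and the trans side chain pseudo-axial on the other face, so acetic acid should approach syn to vinyl and give the all-trans (2S) epimer, which is also the more stable one. The cold acetic acid quench protonates carbon without moving the enol ether into conjugation, so the ketone and the silyl enol ether stay differentiated.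

Step 10
Reactants: 18 (2S,3R,4R)-6-(TBS-oxy)-4-[(1S)-1-(TBS-oxy)-2-methylprop-2-en-1-yl]-3-ethenyl-2-(propan-2-yl)cyclohept-5-en-1-one
Product: 20 (3S,4R,5S,6R)-3-[(1S)-1-(TBS-oxy)-2-methylprop-2-en-1-yl]-4-ethenyl-6-hydroxy-5-(propan-2-yl)cycloheptan-1-one, via hydroxy silyl enol ether 19 (not isolated)
Conditions: LiBH(s-Bu)3 (1.2 equiv), THF, −78 °C; AcOH (6 equiv), then n-Bu4NF (1.2 equiv), −78 to 0 °C
Reagents that add atoms: none
Why: The bulky hydride should attack the ketone from the face away from the adjacent isopropyl group and give the alcohol cis to it, as in reductions of 2-alkylcycloalkanones with this reagent. Buffered fluoride then cleaves only the silyl enol ether, which reacts far faster than the secondary allylic silyl ether; the acid is added first so that the alkoxide cannot take over the silyl group.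

Step 11
Reactants: 20 (3S,4R,5S,6R)-3-[(1S)-1-(TBS-oxy)-2-methylprop-2-en-1-yl]-4-ethenyl-6-hydroxy-5-(propan-2-yl)cycloheptan-1-one
Product: 21 (1R,3R,4S,5R,6S)-6-[(1S)-1-(TBS-oxy)-2-methylprop-2-en-1-yl]-5-ethenyl-1-methyl-4-(propan-2-yl)cycloheptane-1,3-diol
Conditions: CeCl3 (anhydrous), MeLi (4 equiv each), THF, −78 °C; then 20, −78 to −40 °C; aq. NH4Cl
Reagents that add atoms: methyllithium, [Li]C
Why: Organocerium 1,2-addition, chosen because it causes little enolisation or retro-aldol cleavage of a β-hydroxy ketone. The C5 oxygen is pseudo-axial (its cis isopropyl neighbour is equatorial) and shields that face of the C7 carbonyl in a 1,3-diaxial sense, so methyl should enter from the other face and give the cis-1,3-diol.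

Step 12
Reactants: 21 (1R,3R,4S,5R,6S)-6-[(1S)-1-(TBS-oxy)-2-methylprop-2-en-1-yl]-5-ethenyl-1-methyl-4-(propan-2-yl)cycloheptane-1,3-diol; 22 3-(benzyloxy)-4-methoxybenzoic acid
Product: 24 (1R,2S,3R,4S,6R)-4-[(1S)-1-(TBS-oxy)-2-methylprop-2-en-1-yl]-3-ethenyl-6-hydroxy-6-methyl-2-(propan-2-yl)cycloheptyl 3-(benzyloxy)-4-methoxybenzoate, via mixed anhydride 23 (not isolated)
Conditions: 22, 2,4,6-trichlorobenzoyl chloride, Et3N, toluene, rt; then 21, DMAP, 40 °C
Reagents that add atoms: none
Why: Yamaguchi esterification: the mixed anhydride acylates the secondary C5 hydroxyl under DMAP catalysis, and the tertiary C7 hydroxyl does not react. Placing the ester here lets it protect O-5 through the Mitsunobu step, and the benzyl ether keeps the phenol from acting as a nucleophile there.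

Step 13
Reactants: 24 (1R,2S,3R,4S,6R)-4-[(1S)-1-(TBS-oxy)-2-methylprop-2-en-1-yl]-3-ethenyl-6-hydroxy-6-methyl-2-(propan-2-yl)cycloheptyl 3-(benzyloxy)-4-methoxybenzoate
Product: 25 (1S,3aR,4S,5R,7R,8aS)-1-(TBS-oxy)-7-hydroxy-2,7-dimethyl-4-(propan-2-yl)-1,3a,4,5,6,7,8,8a-octahydroazulen-5-yl 3-(benzyloxy)-4-methoxybenzoate
Conditions: second-generation Grubbs catalyst RuCl2(=CHPh)(H2IMes)(PCy3) (5 mol %), CH2Cl2 (0.005 M), 40 °C
Reagents that add atoms: none
Why: Ring-closing metathesis of the vinyl and isopropenyl groups closes the trans-fused cyclopentene with loss of ethene; the two alkenes sit on adjacent trans ring carbons and no other alkene is present.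

Step 14
Reactants: 25 (1S,3aR,4S,5R,7R,8aS)-1-(TBS-oxy)-7-hydroxy-2,7-dimethyl-4-(propan-2-yl)-1,3a,4,5,6,7,8,8a-octahydroazulen-5-yl 3-(benzyloxy)-4-methoxybenzoate
Product: 26 (1S,3aR,4S,5R,7R,8aS)-1,7-dihydroxy-2,7-dimethyl-4-(propan-2-yl)-1,3a,4,5,6,7,8,8a-octahydroazulen-5-yl 3-(benzyloxy)-4-methoxybenzoate
Conditions: HF·pyridine, pyridine, THF, 0 °C to rt
Reagents that add atoms: none
Why: Fluoride cleavage of the secondary allylic silyl ether under buffered conditions that should leave the aryl ester, the benzyl ether and the tertiary alcohol intact.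

Step 15
Reactants: 26 (1S,3aR,4S,5R,7R,8aS)-1,7-dihydroxy-2,7-dimethyl-4-(propan-2-yl)-1,3a,4,5,6,7,8,8a-octahydroazulen-5-yl 3-(benzyloxy)-4-methoxybenzoate
Product: 29 (3aR,4S,5R,7R,8aS)-7-hydroxy-2,7-dimethyl-4-(propan-2-yl)-3,3a,4,5,6,7,8,8a-octahydroazulen-5-yl 3-(benzyloxy)-4-methoxybenzoate, via sulfonylhydrazide adduct 27 (not isolated), via allylic diazene 28 (not isolated)
Conditions: 2-nitrobenzenesulfonylhydrazide, PPh3, DEAD, N-methylmorpholine, THF, −30 °C; then 23 °C
Reagents that add atoms: none
Why: Myers reductive 1,3-transposition: Mitsunobu displacement by the sulfonylhydrazide (inversion at C1), loss of sulfinic acid on warming, and retro-ene loss of N2 from the allylic diazene deliver hydrogen to C3 and move the alkene to C1=C2. The C1 stereocentre that steered the annulation is erased, and the tertiary alcohol and the ester take no part.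

Step 16
Reactants: 29 (3aR,4S,5R,7R,8aS)-7-hydroxy-2,7-dimethyl-4-(propan-2-yl)-3,3a,4,5,6,7,8,8a-octahydroazulen-5-yl 3-(benzyloxy)-4-methoxybenzoate
Product: 30 (1S,2R,3aR,4S,5R,7R,8aS)-1,2-epoxy-7-hydroxy-2,7-dimethyl-4-(propan-2-yl)decahydroazulen-5-yl 3-(benzyloxy)-4-methoxybenzoate
Conditions: mCPBA, NaHCO3, CH2Cl2, 0 °C
Reagents that add atoms: 3-chloroperoxybenzoic acid, OOC(=O)c1cccc(Cl)c1
Why: Prilezhaev epoxidation of the only alkene. Attack anti to the pseudo-axial allylic hydrogens (H-8a and one H-3, both on the β face of the envelope) is torsionally favoured, and the α-disposed C7 hydroxyl can hydrogen-bond to the peracid, so the α-epoxide is expected.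

Step 17
Reactants: 30 (1S,2R,3aR,4S,5R,7R,8aS)-1,2-epoxy-7-hydroxy-2,7-dimethyl-4-(propan-2-yl)decahydroazulen-5-yl 3-(benzyloxy)-4-methoxybenzoate
Product: 31 (1S,2R,3aR,4S,5R,7R,8aS)-1,2-epoxy-7-hydroxy-2,7-dimethyl-4-(propan-2-yl)decahydroazulen-5-yl 3-hydroxy-4-methoxybenzoate
Conditions: H2 (1 atm), Pd/C, EtOAc, rt
Reagents that add atoms: none
Why: Hydrogenolysis of the aryl benzyl ether; no alkene remains, and a trisubstituted non-benzylic epoxide and the ester should be stable under these neutral conditions.

Compound list

1 | methacrolein | C=C(C)C=O | starting material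
2 | tert-butyldimethyl(prop-2-yn-1-yloxy)silane | C#CCO[Si](C)(C)C(C)(C)C | starting material
3 | (3R)-6-(TBS-oxy)-2-methylhex-1-en-4-yn-3-ol | C=C(C)[C@@H](O)C#CCO[Si](C)(C)C(C)(C)C | intermediate
4 | dilithium salt of 3 deprotonated at O-3 and C-6 | [Li+].[Li+].[O-][C@H](C(C)=C)C#C[CH-]O[Si](C)(C)C(C)(C)C | intermediate
5 | (4R)-1-TBS-5-methylhex-5-en-2-yne-1,4-diol (C1 epimers) | C=C(C)[C@@H](O)C#CC(O)[Si](C)(C)C(C)(C)C | intermediate
6 | (4R)-1-TBS-4-(TBS-oxy)-5-methylhex-5-en-2-yn-1-ol | C=C(C)[C@@H](O[Si](C)(C)C(C)(C)C)C#CC(O)[Si](C)(C)C(C)(C)C | intermediate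
7 | (2Z,4S)-1-TBS-4-(TBS-oxy)-5-methylhexa-2,5-dien-1-ol | C=C(C)[C@@H](O[Si](C)(C)C(C)(C)C)/C=C\C(O)[Si](C)(C)C(C)(C)C | intermediate
8 | (2Z,4S)-1-TBS-4-(TBS-oxy)-5-methylhexa-2,5-dien-1-one | CC(C)(C)[Si](C)(C)C(=O)/C=C\[C@H](O[Si](C)(C)C(C)(C)C)C(C)=C | intermediate
9 | triethyl phosphite | CCOP(OCC)OCC | starting material
10 | 1-bromo-2-methylpropane | CC(C)CBr | starting material
11 | diethyl (2-methylpropyl)phosphonate | CCOP(=O)(CC(C)C)OCC | intermediate
12 | diethyl (4-methyl-2-oxopentan-3-yl)phosphonate | CCOP(=O)(OCC)C(C(C)C)C(C)=O | intermediate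
13 | acrolein | C=CC=O | starting material
14 | (3E)-3-(propan-2-yl)hexa-3,5-dien-2-one | CC(=O)/C(C(C)C)=C/C=C | intermediate
15 | lithium (3E)-3-(propan-2-yl)hexa-1,3,5-trien-2-olate | [Li+].[O-]C(=C)/C(C(C)C)=C/C=C | intermediate
16 | lithium (1R,2S)-2-(TBS-oxy)-1-[(3E)-2-methylhexa-3,5-dien-3-yl]-2-[(1Z,3S)-3-(TBS-oxy)-4-methylpenta-1,4-dien-1-yl]cyclopropan-1-olate (alkenyl groups cis) | [Li+].[O-][C@@]1(/C(C(C)C)=C/C=C)C[C@]1(O[Si](C)(C)C(C)(C)C)/C=C\[C@H](O[Si](C)(C)C(C)(C)C)C(C)=C | intermediate
17 | lithium (5R,6R)-3-(TBS-oxy)-5-[(1S)-1-(TBS-oxy)-2-methylprop-2-en-1-yl]-6-ethenyl-7-(propan-2-yl)cyclohepta-1(7),3-dien-1-olate | [Li+].[O-]C1=C(C(C)C)[C@H](C=C)[C@@H]([C@H](O[Si](C)(C)C(C)(C)C)C(C)=C)C=C(O[Si](C)(C)C(C)(C)C)C1 | intermediate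
18 | (2S,3R,4R)-6-(TBS-oxy)-4-[(1S)-1-(TBS-oxy)-2-methylprop-2-en-1-yl]-3-ethenyl-2-(propan-2-yl)cyclohept-5-en-1-one | O=C1CC(O[Si](C)(C)C(C)(C)C)=C[C@H]([C@H](O[Si](C)(C)C(C)(C)C)C(C)=C)[C@@H](C=C)[C@@H]1C(C)C | intermediate
19 | (1R,5R,6S,7S)-3-(TBS-oxy)-5-[(1S)-1-(TBS-oxy)-2-methylprop-2-en-1-yl]-6-ethenyl-7-(propan-2-yl)cyclohept-3-en-1-ol | O[C@@H]1CC(O[Si](C)(C)C(C)(C)C)=C[C@H]([C@H](O[Si](C)(C)C(C)(C)C)C(C)=C)[C@@H](C=C)[C@@H]1C(C)C | intermediate
20 | (3S,4R,5S,6R)-3-[(1S)-1-(TBS-oxy)-2-methylprop-2-en-1-yl]-4-ethenyl-6-hydroxy-5-(propan-2-yl)cycloheptan-1-one | O[C@@H]1CC(=O)C[C@H]([C@H](O[Si](C)(C)C(C)(C)C)C(C)=C)[C@@H](C=C)[C@@H]1C(C)C | intermediate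
21 | (1R,3R,4S,5R,6S)-6-[(1S)-1-(TBS-oxy)-2-methylprop-2-en-1-yl]-5-ethenyl-1-methyl-4-(propan-2-yl)cycloheptane-1,3-diol | O[C@@H]1C[C@](C)(O)C[C@H]([C@H](O[Si](C)(C)C(C)(C)C)C(C)=C)[C@@H](C=C)[C@@H]1C(C)C | intermediate
22 | 3-(benzyloxy)-4-methoxybenzoic acid | COc1ccc(C(=O)O)cc1OCc1ccccc1 | starting material
23 | 3-(benzyloxy)-4-methoxybenzoic 2,4,6-trichlorobenzoic anhydride | COc1ccc(C(=O)OC(=O)c2c(Cl)cc(Cl)cc2Cl)cc1OCc1ccccc1 | intermediate
24 | (1R,2S,3R,4S,6R)-4-[(1S)-1-(TBS-oxy)-2-methylprop-2-en-1-yl]-3-ethenyl-6-hydroxy-6-methyl-2-(propan-2-yl)cycloheptyl 3-(benzyloxy)-4-methoxybenzoate | COc1ccc(C(=O)O[C@@H]2C[C@](C)(O)C[C@H]([C@H](O[Si](C)(C)C(C)(C)C)C(C)=C)[C@@H](C=C)[C@@H]2C(C)C)cc1OCc1ccccc1 | intermediate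
25 | (1S,3aR,4S,5R,7R,8aS)-1-(TBS-oxy)-7-hydroxy-2,7-dimethyl-4-(propan-2-yl)-1,3a,4,5,6,7,8,8a-octahydroazulen-5-yl 3-(benzyloxy)-4-methoxybenzoate | COc1ccc(C(=O)O[C@@H]2C[C@](C)(O)C[C@H]3[C@@H](C=C(C)[C@H]3O[Si](C)(C)C(C)(C)C)[C@@H]2C(C)C)cc1OCc1ccccc1 | intermediate
26 | (1S,3aR,4S,5R,7R,8aS)-1,7-dihydroxy-2,7-dimethyl-4-(propan-2-yl)-1,3a,4,5,6,7,8,8a-octahydroazulen-5-yl 3-(benzyloxy)-4-methoxybenzoate | COc1ccc(C(=O)O[C@@H]2C[C@](C)(O)C[C@H]3[C@@H](C=C(C)[C@H]3O)[C@@H]2C(C)C)cc1OCc1ccccc1 | intermediate
27 | N-alkyl-N-(2-nitrobenzenesulfonyl)hydrazine from 26 (nitrogen on C1 with inversion) | COc1ccc(C(=O)O[C@@H]2C[C@](C)(O)C[C@H]3[C@@H](C=C(C)[C@@H]3N(N)S(=O)(=O)c3ccccc3[N+](=O)[O-])[C@@H]2C(C)C)cc1OCc1ccccc1 | intermediate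
28 | allylic monoalkyl diazene from 27 (N=NH on C1) | COc1ccc(C(=O)O[C@@H]2C[C@](C)(O)C[C@H]3[C@@H](C=C(C)[C@@H]3N=N)[C@@H]2C(C)C)cc1OCc1ccccc1 | intermediate
29 | (3aR,4S,5R,7R,8aS)-7-hydroxy-2,7-dimethyl-4-(propan-2-yl)-3,3a,4,5,6,7,8,8a-octahydroazulen-5-yl 3-(benzyloxy)-4-methoxybenzoate | COc1ccc(C(=O)O[C@@H]2C[C@](C)(O)C[C@H]3[C@@H](CC(C)=C3)[C@@H]2C(C)C)cc1OCc1ccccc1 | intermediate
30 | (1S,2R,3aR,4S,5R,7R,8aS)-1,2-epoxy-7-hydroxy-2,7-dimethyl-4-(propan-2-yl)decahydroazulen-5-yl 3-(benzyloxy)-4-methoxybenzoate | COc1ccc(C(=O)O[C@@H]2C[C@](C)(O)C[C@H]3[C@@H](C[C@@]4(C)O[C@@H]34)[C@@H]2C(C)C)cc1OCc1ccccc1 | intermediate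
31 | (1S,2R,3aR,4S,5R,7R,8aS)-1,2-epoxy-7-hydroxy-2,7-dimethyl-4-(propan-2-yl)decahydroazulen-5-yl 3-hydroxy-4-methoxybenzoate | COc1ccc(C(=O)O[C@@H]2C[C@](C)(O)C[C@H]3[C@@H](C[C@@]4(C)O[C@@H]34)[C@@H]2C(C)C)cc1O | target

Total step count: 17. Longest linear sequence: 14 steps (steps 1–5, then 9–17); steps 6–8 form the second branch.

Least certain steps

Step 9 (key step). Two stereochemical processes are not secured by precedent. The first is the facial sense and level of induction by the silyloxy stereocentre; this is decided by the ligand antipode chosen in step 1 and is erased in step 15, so it is a matter of supply, not of route. The second is more serious: protonation of the ring enolate at the isopropyl-bearing carbon may occur on the wrong face, since kinetic protonation often enters anti to the neighbouring substituent, and 18 cannot be equilibrated with base because enolisation on the other side of the ketone would pull the enol ether into conjugation. The fallback moves this centre to thermodynamic control. Starting from 18 (as an epimer mixture), ethylene glycol with catalytic TsOH in CH2Cl2 exchanges the silyl enol ether for a dioxolane and equilibrates the α-centre by acid-catalysed enolisation to the all-trans β-keto ketal F1. LiBH(s-Bu)3 then gives the cis alcohol, hydroxy ketal F2, and PPTS in wet acetone releases the ketone, rejoining the route at 20.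

Step 2. The second metalation may be slow or may occur elsewhere (for example at the allylic methyl) because the substrate already carries an alkoxide, and the propargylic anion may react through its allenyl form; either would lower the amount of C-silyl carbinol. The fallback brings in silicon by acyl-anion chemistry. Starting from 1, the same zinc-catalysed alkynylation with 3,3-diethoxyprop-1-yne gives the alkynol acetal F3, and TBSCl/imidazole gives the silyl ether F4. Heating with 1H-benzotriazole in toluene exchanges one ethoxy group to give the N,O-acetal F5. n-BuLi at −78 °C followed by TBSCl gives the C-silylated N,O-acetal F6, which dilute aqueous acid hydrolyses to the ynoylsilane F7. Semi-hydrogenation over Pd/CaCO3 poisoned with Pb(OAc)2 rejoins the route at 8.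

Step 11. Facial selectivity of the methyl addition on a flexible seven-membered ring may be low, or delivery from the metal alkoxide may favour the wrong face; retro-aldol cleavage is a second risk. The fallback sets C7 by hydroxyl-directed oxygen delivery. Starting from 20, Cp2TiMe2 in toluene at 65 °C gives the exocyclic alkene F8. VO(acac)2 with t-BuOOH epoxidises this homoallylic alkene from the face of the C5 hydroxyl to give the spiro-epoxide F9, and LiBHEt3 opens it at the CH2 carbon, rejoining the route at 21.

Step 15. The Mitsunobu displacement at a secondary carbinol flanked by the ring fusion and a methyl-bearing alkene carbon may be diverted to allylic (SN2′-type) attack or elimination, which would give the untransposed alkene or a diene. The fallback reaches the same allylic diazene by reduction of a hydrazone. Starting from 26, MnO2 oxidises the allylic alcohol to the enone F10, and TsNHNH2 in ethanol gives the tosylhydrazone F11. Catecholborane followed by NaOAc reduces the C=N bond, and loss of sulfinate and N2 with 1,5-hydrogen shift rejoins the route at 29.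

Further compounds

F1 | step 9 | (8S,9R,10S)-10-[(1S)-1-(TBS-oxy)-2-methylprop-2-en-1-yl]-9-ethenyl-8-(propan-2-yl)-1,4-dioxaspiro[4.6]undecan-7-one | O=C1CC2(OCCO2)C[C@H]([C@H](O[Si](C)(C)C(C)(C)C)C(C)=C)[C@@H](C=C)[C@@H]1C(C)C
F2 | step 9 | (7R,8S,9R,10S)-10-[(1S)-1-(TBS-oxy)-2-methylprop-2-en-1-yl]-9-ethenyl-8-(propan-2-yl)-1,4-dioxaspiro[4.6]undecan-7-ol | O[C@@H]1CC2(OCCO2)C[C@H]([C@H](O[Si](C)(C)C(C)(C)C)C(C)=C)[C@@H](C=C)[C@@H]1C(C)C
F3 | step 2 | (3R)-6,6-diethoxy-2-methylhex-1-en-4-yn-3-ol | C=C(C)[C@@H](O)C#CC(OCC)OCC
F4 | step 2 | (3R)-3-(TBS-oxy)-6,6-diethoxy-2-methylhex-1-en-4-yne | C=C(C)[C@@H](O[Si](C)(C)C(C)(C)C)C#CC(OCC)OCC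
F5 | step 2 | 1-[(4R)-4-(TBS-oxy)-1-ethoxy-5-methylhex-5-en-2-yn-1-yl]-1H-benzotriazole (C1 epimers) | C=C(C)[C@@H](O[Si](C)(C)C(C)(C)C)C#CC(OCC)n1nnc2ccccc12
F6 | step 2 | 1-[(4R)-1-TBS-4-(TBS-oxy)-1-ethoxy-5-methylhex-5-en-2-yn-1-yl]-1H-benzotriazole (C1 epimers) | C=C(C)[C@@H](O[Si](C)(C)C(C)(C)C)C#CC(OCC)([Si](C)(C)C(C)(C)C)n1nnc2ccccc12
F7 | step 2 | (4R)-1-TBS-4-(TBS-oxy)-5-methylhex-5-en-2-yn-1-one | C=C(C)[C@@H](O[Si](C)(C)C(C)(C)C)C#CC(=O)[Si](C)(C)C(C)(C)C
F8 | step 11 | (1R,2S,3R,4S)-4-[(1S)-1-(TBS-oxy)-2-methylprop-2-en-1-yl]-3-ethenyl-6-methylidene-2-(propan-2-yl)cycloheptan-1-ol | O[C@@H]1CC(=C)C[C@H]([C@H](O[Si](C)(C)C(C)(C)C)C(C)=C)[C@@H](C=C)[C@@H]1C(C)C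
F9 | step 11 | (3R,5R,6S,7R,8S)-8-[(1S)-1-(TBS-oxy)-2-methylprop-2-en-1-yl]-7-ethenyl-6-(propan-2-yl)-1-oxaspiro[2.6]nonan-5-ol | O[C@@H]1C[C@]2(OC2)C[C@H]([C@H](O[Si](C)(C)C(C)(C)C)C(C)=C)[C@@H](C=C)[C@@H]1C(C)C
F10 | step 15 | (3aS,4S,5R,7R,8aS)-7-hydroxy-2,7-dimethyl-1-oxo-4-(propan-2-yl)-1,3a,4,5,6,7,8,8a-octahydroazulen-5-yl 3-(benzyloxy)-4-methoxybenzoate | COc1ccc(C(=O)O[C@@H]2C[C@](C)(O)C[C@H]3[C@@H](C=C(C)C3=O)[C@@H]2C(C)C)cc1OCc1ccccc1
F11 | step 15 | 4-methylbenzenesulfonylhydrazone of F10 at C1 | COc1ccc(C(=O)O[C@@H]2C[C@](C)(O)C[C@H]3[C@@H](C=C(C)C3=NNS(=O)(=O)c3ccc(C)cc3)[C@@H]2C(C)C)cc1OCc1ccccc1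
A1 | alternative 1 | (4R)-4-[(2S)-1-(TBS-oxy)-3-methylbutan-2-yl]cyclopent-2-en-1-one | O=C1C=C[C@H]([C@H](C(C)C)CO[Si](C)(C)C(C)(C)C)C1
A2 | alternative 2 | trans-fused 5-hydroxy-7-methyl-4-(prop-1-en-2-yl)-7-(triethylsilyloxy)-3,3a,4,5,6,7,8,8a-octahydroazulen-2-yl trifluoromethanesulfonate (5-hydroxyl trans to isopropenyl) | O[C@H]1C[C@](C)(O[Si](CC)(CC)CC)C[C@H]2[C@@H](CC(OS(=O)(=O)C(F)(F)F)=C2)[C@@H]1C(C)=C
A3 | alternative 3 | trans-fused 5-(TBS-oxy)-2-methyl-4-(propan-2-yl)-3,3a,4,5,6,8,8a-heptahydroazulene with C7 as a spiro-1,3-dithiane | CC(C)(C)[Si](C)(C)O[C@@H]1CC2(SCCCS2)C[C@H]2[C@@H](CC(C)=C2)[C@@H]1C(C)C
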